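## Structural features

The target is a tetracyclic depsidone, C19H16O8. Two benzene rings (ring A and ring C) are joined twice: by a diaryl ether oxygen (A5–O–Ca) and by an aryl ester (A4–C(=O)–O–Cb), which together close the seven-membered dioxepinone ring B. A five-membered hydroxy-lactone (3-hydroxyphthalide, ring D) is fused to ring C across Ce–Cf. Ring A carries a methoxy group, two methyl groups and one hydrogen. Ring C is hexasubstituted, with six different neighbours in the order ether oxygen (Ca), ester oxygen (Cb), methyl (Cc), free phenol (Cd), lactone carbonyl (Ce), lactol carbon (Cf). The only stereocentre is the lactol carbon on Cf, which is (R) and has no stereogenic neighbour. It is the cyclic hemiacetal of an ortho-formyl benzoic acid, so it can lose its configuration by ring opening and cannot be carried through a long sequence. Fragile groups are the depsidone aryl ester (hydroxide, alkoxide), the lactol (base, alcohol exchange, oxidants), the electron-rich ring A with one open position (electrophilic halogen) and the chelated phenol on Cd (competes in acylations). The real difficulty is the fully substituted ring C together with an ether oxygen flanked by four ortho substituents, a poor case for any aryl–oxygen coupling. The key step exploits the ring C pattern of oxygens on Cb and Cd around the methyl-bearing Cc, with a carboxyl on Ce. This is the aromatised form of a 2-methylcyclohexane-1,3-dione carboxylate, so Ce–Cf and Cb–Cc can be formed by annulation of a β-keto ester (Cc, Cd, Ce) with an enoate (Cb, Ca, Cf) that already carries the ring A oxygen on Ca and a masked formyl group on Cf.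

## Logic of the disconnections

**20 back to 19 and 18.** No skeletal bond is cut, only the exocyclic acyl–oxygen bond on the lactol oxygen. The stereocentre is labile, so it is introduced last, by acylating racemic 18 under conditions in which its enantiomers interconvert, and the acyl group of 19 is then removed. Everything before 18 can be handled as racemic or achiral material. The forward steps demand an enantioselective acyl transfer that prefers the lactol hydroxyl to the Cd phenol, and a deacylation that breaks only the acyl–oxygen bond under neutral conditions.

**18 back to 17.** The lactone bond of ring D, between the Ce carbonyl and the lactol oxygen, is cut, and the lactol carbon is returned to a formyl group on Cf beside a methyl ester on Ce. Ring D and the stereocentre are replaced by two robust groups that survive closure of ring B. The forward step must cleave a hindered methyl ester without touching the depsidone ester, which is possible only with help from the neighbouring formyl group.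

**17 back to 15.** The ring B ester bond between the ring A carbonyl and the oxygen on Cb is cut. Only the Cb hydroxyl can reach the ring A carboxyl (seven-membered ring), so the closure has no regiochemical ambiguity. The tricycle opens to a diaryl ether hydroxy acid. The forward step must activate a 2,6-disubstituted benzoic acid, which calls for an acylium-type activation, and the lactol must not yet exist.

**15 back to 14.** The free acid and the aldehyde are masked as a tert-butyl ester and a dimethyl acetal. Both fall under one mild acid treatment, while the ring C methyl ester stays.

**14 back to 13.** Ring C is de-aromatised by formal addition of two hydrogens, to the cyclohexane-1,3-dione. A hexasubstituted arene is thereby turned into the product of an annulation, and its four sp3 centres are of no consequence. The forward dehydrogenation must spare the acetal and the electron-rich ring A.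

**13 back to 10 and 11.** The bonds Ce–Cf and Cb–Cc are cut. Ring C falls into a five-carbon keto ester and a four-carbon enoate, and the ether oxygen on Ca becomes the oxygen of an ordinary alkyl aryl ether. The forward step needs the keto ester to add through Ce to Cf only, and the Claisen closure onto Cb to win over every other acylation. For this reason the ring A carboxyl is kept as a tert-butyl ester: it is inert to methoxide, blocked against Dieckmann closure from Ca, and removable later together with the acetal.

**10 back to 6 and 7 (through 8 and 9).** The Ca=Cf double bond is cut as an aldol condensation. The enoate reduces to an aryloxyacetate and a two-carbon aldehyde acetal. The forward step needs clean enolisation of 6 beside the ring A ester and dehydration toward the ester.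

**6 back to 4 and 5.** The O–CH2 bond is cut. This is where the future diaryl ether bond is actually made, as the alkylation of a phenol and not as an aryl–oxygen coupling. The forward step must alkylate a chelated, di-ortho-substituted phenol.

**4 back to 3, 2 and 1.** The tert-butyl ester is exchanged for the methyl ester, and the methyl ether is cut to the phenol. Compound 1 already holds every carbon of ring A in the right place. The forward steps need mono-methylation at the non-chelated hydroxyl, saponification of a hindered ester, and tert-butylation by alkylation of the carboxylate.

## Other disconnections considered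

**Alternative 1:** The cut is the ether bond A5–O on Ca, closed last as ring B while ring A is still a cyclohexa-1,3-diene. In the forward sense the depside A2 (ring A a β-triflyloxy dienoate, ring C with a free phenol on Ca) is treated with mild base. The phenoxide adds to A5, the β-carbon of the unsaturated ester, triflate leaves, and the dihydrodepsidone A1 results, racemic at the ring A CH–CH3 carbon and still to be dehydrogenated.
- In its favour: the crowded ether oxygen is attached to an activated sp2 carbon by intramolecular addition–elimination, the depside ester is made early by ordinary acylation, and two ring-sized fragments are joined late.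
- Equal or better: on the ether problem it is the equal of the chosen plan, which also avoids an aryl–oxygen coupling; on convergence it is the better one.
- Against it here: the hexasubstituted ring C must be available ready-made, with Cb acylated and the Ca and Cd hydroxyls free. The hardest part of the molecule is therefore left to a separate synthesis, most probably by the annulation used in the chosen route, and three ring C oxygens must be told apart. The aryl ester of A2 is exposed to phenoxide (acyl migration, cleavage), and a hard oxygen nucleophile may attack sulfur of the triflate instead of carbon. The closure is a 7-endo attack, less favourable than a 6-exo Claisen closure. Ring A must still be aromatised in the presence of the acetal and the depsidone ester, so the oxidation is moved to the other ring, not saved.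
- Comparison: both key steps are polar, base-mediated and end in an irreversible event (loss of triflate there, formation of the dione enolate here). Two ring syntheses and the protecting-group traffic on ring C should make it longer than the chosen linear sequence.

**Alternative 2:** The cut is the lactone O–CH2 bond of ring D, so the lactol carbon derives from a methyl group on Cf. In the forward sense the depsidone acid A4 (CO2H on Ce, CH3 on Cf, acetate on Cd) is exposed to PhI(OAc)2 and I2 under light. An oxygen-centred carboxyl radical removes a hydrogen from the ortho methyl, and the oxidised benzylic carbon is captured by the carboxylate to give the phthalide acetate A3.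
- In its favour: ring C of A4 has a simple methyl/carboxyl β-orcinol pattern, so both rings lie close to commercial orsellinate-type building blocks. The site of attack is unambiguous because only one methyl is ortho to the carboxyl. A C–H bond is used directly and no acetal is carried.
- Equal or better: on the directness of forming ring D and on avoiding an acid-labile group it is the better plan. Its radical mechanism is also less sensitive to steric crowding.
- Against it here: A3 is one oxidation level short. Raising the phthalide CH2 to the lactol needs a second benzylic oxidation on a molecule with three other aryl methyl groups and an electron-rich ring A, whose single open position is exposed to the electrophilic iodine reagent already in the key step. The phenol must be protected and released. The disconnection does not say how the depsidone core with its hindered ether is made.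
- Comparison: in the chosen plan Cf enters at the aldehyde level and needs no later oxidation, and the ether problem is solved within the same sequence. Once a core synthesis and the extra oxidation are added, the step count should be no shorter.

**Alternative 3:** The cut runs through ring A at A5–A6 and A3–A4. In the forward sense the pyrone A6 acts as diene toward the alkyne of the aryloxypropiolate A7, in which ring C with a protected lactol is already complete. Cycloaddition and loss of CO2 give the diaryl ether A5 with ring A aromatic.
- In its favour: ring A is aromatic as formed and needs no oxidant. The ether oxygen again sits on a non-aromatic carbon. Regiochemistry follows from matched polarisation, the nucleophilic C3 of the 4-methoxypyrone bonding to the β-carbon of the ynoate.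
- Equal or better: on redox economy it is better than the chosen plan; on the ether problem it is its equal.
- Against it here: it builds the ring that can be bought (ring A is 1 apart from protecting groups) and requires the hexasubstituted ring C as a starting fragment. An aryl ynol ether conjugated to an ester is hard to prepare from a hindered phenol and is prone to hydration and thermal decomposition, while pyrone cycloadditions usually need prolonged heating. Both new bonds join fully substituted carbons, and any regiochemical leak gives an isomer that is hard to remove. Three benzyl groups must come off afterwards.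
- Comparison: it is a thermal pericyclic sequence driven by gas evolution, against an ionic annulation at the boiling point of methanol. The steps after the key step are similar in number, but the way to A7 should be longer than the six steps that lead to 10.

Key step: step 7

Remark on the chemistry: the lactol carbon can epimerise through the ring-opened formyl acid. It is assumed that (R)-20 keeps its configuration under neutral, aprotic conditions long enough to be isolated, so the stereocentre is set in step 12 and unveiled only in step 13.

## Route

Step 1
Reactants: 1 atraric acid (methyl 2,4-dihydroxy-3,6-dimethylbenzoate)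
Product: 2 methyl 2-hydroxy-4-methoxy-3,6-dimethylbenzoate
Conditions: MeI (1.1 equiv), K2CO3, acetone, reflux
Reagents that add atoms: iodomethane, CI
Why: Williamson O-methylation; the 4-hydroxyl is the more acidic and unhindered one, whereas the 2-hydroxyl is hydrogen-bonded to the ester carbonyl and flanked by methyl, so one equivalent of MeI should methylate the 4-position only.

Step 2
Reactants: 2 methyl 2-hydroxy-4-methoxy-3,6-dimethylbenzoate
Product: 3 2-hydroxy-4-methoxy-3,6-dimethylbenzoic acid
Conditions: KOH, DMSO/H2O, 90 °C; then 1 M HCl, 0 °C, pH 2
Reagents that add atoms: potassium hydroxide, [K+].[OH-]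
Why: Saponification of a hindered salicylate with poorly solvated hydroxide; the product stays as its dianion until a short, cold acidification, which limits decarboxylation of the electron-rich salicylic acid.

Step 3
Reactants: 3 2-hydroxy-4-methoxy-3,6-dimethylbenzoic acid
Product: 4 tert-butyl 2-hydroxy-4-methoxy-3,6-dimethylbenzoate
Conditions: Me2NCH(OtBu)2, toluene, 80 °C
Reagents that add atoms: N,N-dimethylformamide di-tert-butyl acetal, CN(C)C(OC(C)(C)C)OC(C)(C)C
Why: Esterification by O-alkylation of the carboxylate with the tert-butyl cation equivalent released from the formamide acetal, which needs no attack on the shielded carbonyl carbon; the chelated phenol should not be alkylated.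

Step 4
Reactants: 4 tert-butyl 2-hydroxy-4-methoxy-3,6-dimethylbenzoate; 5 methyl bromoacetate
Product: 6 tert-butyl 4-methoxy-2-(2-methoxy-2-oxoethoxy)-3,6-dimethylbenzoate
Conditions: Cs2CO3, DMF, 60 °C
Reagents that add atoms: none
Why: Williamson etherification with a reactive α-bromo ester; Cs2CO3 in DMF breaks the internal hydrogen bond and gives a free phenoxide, enough for a di-ortho-substituted phenol. This makes the future O–Ca bond of the diaryl ether as a simple alkylation.

Step 5
Reactants: 6 tert-butyl 4-methoxy-2-(2-methoxy-2-oxoethoxy)-3,6-dimethylbenzoate; 7 dimethoxyacetaldehyde (anhydrous, extracted and distilled from the commercial aqueous solution)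
Product: 8 tert-butyl 2-[(3-hydroxy-1,4,4-trimethoxy-1-oxobutan-2-yl)oxy]-4-methoxy-3,6-dimethylbenzoate (racemic, both diastereomers)
Conditions: LiN(iPr)2 (1.05 equiv), THF, −78 °C; then 7, −78 °C; AcOH quench
Reagents that add atoms: none
Why: Directed aldol addition of a lithium ester enolate; kinetic deprotonation occurs at the O–CH2–CO2Me position, by far the most acidic, and the low temperature and the bulk of the tert-butyl ester hold back Dieckmann closure onto ring A. Two stereocentres form without control and both are destroyed in step 6.

Step 6
Reactants: 8 tert-butyl 2-[(3-hydroxy-1,4,4-trimethoxy-1-oxobutan-2-yl)oxy]-4-methoxy-3,6-dimethylbenzoate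
Product: 10 methyl 2-[2-(tert-butoxycarbonyl)-5-methoxy-3,6-dimethylphenoxy]-4,4-dimethoxybut-2-enoate (alkene isomer mixture), via β-mesyloxy ester 9 (not isolated)
Conditions: MsCl, Et3N, CH2Cl2, 0 °C; then DBU, rt
Reagents that add atoms: none
Why: Mesylation followed by E1cB elimination (DBU removes the acidic hydrogen next to the ester, mesylate leaves) gives the conjugated enoate; either alkene geometry serves because the alkene is consumed in step 7.

Step 7
Reactants: 10 methyl 2-[2-(tert-butoxycarbonyl)-5-methoxy-3,6-dimethylphenoxy]-4,4-dimethoxybut-2-enoate; 11 methyl 3-oxopentanoate
Product: 13 methyl 3-[2-(tert-butoxycarbonyl)-5-methoxy-3,6-dimethylphenoxy]-2-(dimethoxymethyl)-5-methyl-4,6-dioxocyclohexane-1-carboxylate (stereoisomer/enol mixture), via Michael adduct 12 (not isolated)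
Conditions: NaOMe (1.5 equiv), MeOH, 65 °C; then AcOH to pH 5, 0 °C
Reagents that add atoms: none
Why: Michael–Claisen annulation: methoxide generates the stabilised anion of 11 at its central carbon (Ce), which adds to the only electrophilic alkene carbon of 10, the β-carbon Cf, to give 12 (bond Ce–Cf); the ester and the inductive pull of the acetal offset the donor effect of the α-aryloxy group. Proton exchange in methanol then supplies a small equilibrium share of the enolate on the ethyl-ketone methylene (Cc), which attacks the former enoate ester carbon (Cb) and expels methoxide (bond Cb–Cc). Ring C closes in the 6-exo-trig mode, with the enolate double bond inside the new ring, the favoured mode of Claisen and Dieckmann closures. Both events are reversible until the product, a vinylogous acid, is deprotonated by methoxide, and this enolate formation draws the sequence to 13. The closest known reaction is the alkoxide-mediated condensation of acetoacetates or 3-oxopentanoates with crotonates to dihydro-orsellinates. Four sp3 centres (Ca, Cc, Ce, Cf) are created without control and all vanish on aromatisation in step 8, so no controlling element is needed. The selectivities required are attack through Ce and not Cc in the first event (secured by the far higher acidity of the doubly activated carbon), conjugate and not carbonyl addition (soft stabilised anion), and closure onto Cb alone: the other carbon acylations would give four-membered rings, and the ring A ester is a tert-butyl ester between two ortho substituents, inert to methoxide and to the short-lived α-aryloxy enolate, which methanol protonates before it can close a benzofuranone.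

Step 8
Reactants: 13 methyl 3-[2-(tert-butoxycarbonyl)-5-methoxy-3,6-dimethylphenoxy]-2-(dimethoxymethyl)-5-methyl-4,6-dioxocyclohexane-1-carboxylate
Product: 14 methyl 3-[2-(tert-butoxycarbonyl)-5-methoxy-3,6-dimethylphenoxy]-2-(dimethoxymethyl)-4,6-dihydroxy-5-methylbenzoate
Conditions: DDQ (1.05 equiv), anhydrous 1,4-dioxane, 80 °C
Reagents that add atoms: none
Why: Quinone dehydrogenation: DDQ abstracts hydride from the enol form of the dione (the Ca–H, allylic to the enol and next to the aryloxy oxygen, is the most hydridic), and loss of the Cf proton with tautomerisation gives the resorcinol; every stereoisomer and tautomer of 13 converges on one arene. One equivalent in an anhydrous medium is chosen to spare the acetal and the electron-rich product.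

Step 9
Reactants: 14 methyl 3-[2-(tert-butoxycarbonyl)-5-methoxy-3,6-dimethylphenoxy]-2-(dimethoxymethyl)-4,6-dihydroxy-5-methylbenzoate
Product: 15 2-[6-formyl-2,4-dihydroxy-5-(methoxycarbonyl)-3-methylphenoxy]-4-methoxy-3,6-dimethylbenzoic acid
Conditions: TFA/CH2Cl2 (1:3), H2O (5 equiv), 0 °C to rt
Reagents that add atoms: water, O
Why: Acidolysis of the tert-butyl ester (alkyl–oxygen cleavage, the cation leaving as isobutene) and hydrolysis of the dimethyl acetal occur under the same mild aqueous acid; the methyl ester, aryl ethers and phenols are stable, and the aldehyde has no ortho hydroxyl to engage.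

Step 10
Reactants: 15 2-[6-formyl-2,4-dihydroxy-5-(methoxycarbonyl)-3-methylphenoxy]-4-methoxy-3,6-dimethylbenzoic acid
Product: 17 methyl 6-formyl-8-hydroxy-3-methoxy-1,4,9-trimethyl-11-oxo-11H-dibenzo[b,e][1,4]dioxepine-7-carboxylate, via mixed trifluoroacetic anhydride 16 (not isolated)
Conditions: (CF3CO)2O (3 equiv), toluene (high dilution), 0 °C to rt; then H2O/THF, rt (neutral work-up)
Reagents that add atoms: none
Why: Trifluoroacetic anhydride turns the hindered, electron-rich ring A acid into a mixed anhydride with acylium character, which is captured by the Cb phenol, the only hydroxyl able to reach it (seven-membered ring B; the Cd phenol would need a nine-membered ring); this is the classical way to acylate phenols with 2,6-disubstituted benzoic acids. Transient aryl trifluoroacetates are solvolysed in the neutral aqueous work-up.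

Step 11
Reactants: 17 methyl 6-formyl-8-hydroxy-3-methoxy-1,4,9-trimethyl-11-oxo-11H-dibenzo[b,e][1,4]dioxepine-7-carboxylate
Product: 18 racemic 1,4-dihydroxy-10-methoxy-5,8,11-trimethyl-1H-isobenzofuro[4,5-b][1,4]benzodioxepine-3,7-dione (racemic lactol)
Conditions: NaHCO3, THF/H2O, rt; then 1 M HCl, 0 °C, pH 2–3
Reagents that add atoms: water, O
Why: Neighbouring-group ester hydrolysis: near pH 8 the hydrate monoanion of the ortho formyl group attacks the flanking methyl ester (5-exo-trig), methoxide leaves, and acidification closes the hydroxyphthalide ring D; this formyl-assisted path is far faster than attack of hydroxide on the hindered depsidone ester, which bicarbonate should leave intact. The lactol carbon forms as a racemate.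

Step 12
Reactants: 18 racemic 1,4-dihydroxy-10-methoxy-5,8,11-trimethyl-1H-isobenzofuro[4,5-b][1,4]benzodioxepine-3,7-dione
Product: 19 (1R)-4-hydroxy-10-methoxy-5,8,11-trimethyl-3,7-dioxo-1,3-dihydro-7H-isobenzofuro[4,5-b][1,4]benzodioxepin-1-yl 2-methylpropanoate
Conditions: (i-PrCO)2O (1.3 equiv), benzotetramisole (10 mol %, the antipode that gives the (R)-ester), i-Pr2NEt, CHCl3, 0 °C
Reagents that add atoms: isobutyric anhydride, CC(C)C(=O)OC(=O)C(C)C
Why: Acylative dynamic kinetic resolution of a lactol by a chiral isothiourea Lewis base: the amine keeps the enantiomers of 18 in equilibrium through the ring-opened formyl carboxylate while the chiral N-acyl isothiouronium ion passes the isobutyryl group faster to one of them, so the catalyst sets the stereocentre; the catalyst antipode that delivers (R) is to be fixed in a small preliminary run. The chelated, flanked Cd phenol should react more slowly than the lactol hydroxyl with the branched anhydride.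

Step 13
Reactants: 19 (1R)-4-hydroxy-10-methoxy-5,8,11-trimethyl-3,7-dioxo-1,3-dihydro-7H-isobenzofuro[4,5-b][1,4]benzodioxepin-1-yl 2-methylpropanoate
Product: 20 (1R)-1,4-dihydroxy-10-methoxy-5,8,11-trimethyl-1H-isobenzofuro[4,5-b][1,4]benzodioxepine-3,7-dione (the target, R at the lactol carbon)
Conditions: immobilised Candida antarctica lipase B, n-BuOH (5 equiv), MTBE, 30 °C; filtration, crystallisation without basic wash
Reagents that add atoms: none
Why: Lipase-catalysed alcoholysis breaks only the acyl–oxygen bond of the exocyclic ester (serine acyl-enzyme, acyl passed to butanol), so both C–O bonds at the stereocentre stay intact and (R) is retained; the medium is neutral, non-aqueous and amine-free, as the ring–chain-labile lactol requires. A hydrolase matched to the (R)-ester also leaves residual (S)-ester behind, which should raise the enantiomeric purity.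

## Compound list

1 | atraric acid (methyl 2,4-dihydroxy-3,6-dimethylbenzoate) | COC(=O)c1c(C)cc(O)c(C)c1O | starting material
2 | methyl 2-hydroxy-4-methoxy-3,6-dimethylbenzoate | COC(=O)c1c(C)cc(OC)c(C)c1O | intermediate
3 | 2-hydroxy-4-methoxy-3,6-dimethylbenzoic acid | OC(=O)c1c(C)cc(OC)c(C)c1O | intermediate
4 | tert-butyl 2-hydroxy-4-methoxy-3,6-dimethylbenzoate | CC(C)(C)OC(=O)c1c(C)cc(OC)c(C)c1O | intermediate
5 | methyl bromoacetate | COC(=O)CBr | starting material
6 | tert-butyl 4-methoxy-2-(2-methoxy-2-oxoethoxy)-3,6-dimethylbenzoate | COC(=O)COc1c(C)c(OC)cc(C)c1C(=O)OC(C)(C)C | intermediate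
7 | dimethoxyacetaldehyde | COC(OC)C=O | starting material
8 | tert-butyl 2-[(3-hydroxy-1,4,4-trimethoxy-1-oxobutan-2-yl)oxy]-4-methoxy-3,6-dimethylbenzoate (racemic diastereomer mixture) | COC(=O)C(Oc1c(C)c(OC)cc(C)c1C(=O)OC(C)(C)C)C(O)C(OC)OC | intermediate
9 | tert-butyl 4-methoxy-3,6-dimethyl-2-{[1,4,4-trimethoxy-3-(methylsulfonyloxy)-1-oxobutan-2-yl]oxy}benzoate | COC(=O)C(Oc1c(C)c(OC)cc(C)c1C(=O)OC(C)(C)C)C(OS(C)(=O)=O)C(OC)OC | intermediate (not isolated)
10 | methyl 2-[2-(tert-butoxycarbonyl)-5-methoxy-3,6-dimethylphenoxy]-4,4-dimethoxybut-2-enoate (either alkene geometry) | COC(=O)C(Oc1c(C)c(OC)cc(C)c1C(=O)OC(C)(C)C)=CC(OC)OC | intermediate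
11 | methyl 3-oxopentanoate | CCC(=O)CC(=O)OC | starting material
12 | dimethyl 2-[2-(tert-butoxycarbonyl)-5-methoxy-3,6-dimethylphenoxy]-3-(dimethoxymethyl)-4-propanoylpentanedioate (stereoisomer mixture) | COC(=O)C(Oc1c(C)c(OC)cc(C)c1C(=O)OC(C)(C)C)C(C(OC)OC)C(C(=O)CC)C(=O)OC | intermediate (not isolated)
13 | methyl 3-[2-(tert-butoxycarbonyl)-5-methoxy-3,6-dimethylphenoxy]-2-(dimethoxymethyl)-5-methyl-4,6-dioxocyclohexane-1-carboxylate (stereoisomer and enol-tautomer mixture) | COC(=O)C1C(=O)C(C)C(=O)C(Oc2c(C)c(OC)cc(C)c2C(=O)OC(C)(C)C)C1C(OC)OC | intermediate
14 | methyl 3-[2-(tert-butoxycarbonyl)-5-methoxy-3,6-dimethylphenoxy]-2-(dimethoxymethyl)-4,6-dihydroxy-5-methylbenzoate | COC(=O)c1c(O)c(C)c(O)c(Oc2c(C)c(OC)cc(C)c2C(=O)OC(C)(C)C)c1C(OC)OC | intermediate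
15 | 2-[6-formyl-2,4-dihydroxy-5-(methoxycarbonyl)-3-methylphenoxy]-4-methoxy-3,6-dimethylbenzoic acid | COC(=O)c1c(O)c(C)c(O)c(Oc2c(C)c(OC)cc(C)c2C(=O)O)c1C=O | intermediate
16 | mixed anhydride of 15 (ring A carboxyl) with trifluoroacetic acid | COC(=O)c1c(O)c(C)c(O)c(Oc2c(C)c(OC)cc(C)c2C(=O)OC(=O)C(F)(F)F)c1C=O | intermediate (not isolated)
17 | methyl 6-formyl-8-hydroxy-3-methoxy-1,4,9-trimethyl-11-oxo-11H-dibenzo[b,e][1,4]dioxepine-7-carboxylate | COc1cc(C)c2c(c1C)Oc1c(c(C)c(O)c(C(=O)OC)c1C=O)OC2=O | intermediate
18 | racemic 1,4-dihydroxy-10-methoxy-5,8,11-trimethyl-1H-isobenzofuro[4,5-b][1,4]benzodioxepine-3,7-dione | COc1cc(C)c2c(c1C)Oc1c(c(C)c(O)c3c1C(O)OC3=O)OC2=O | intermediate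
19 | (1R)-4-hydroxy-10-methoxy-5,8,11-trimethyl-3,7-dioxo-1,3-dihydro-7H-isobenzofuro[4,5-b][1,4]benzodioxepin-1-yl 2-methylpropanoate | COc1cc(C)c2c(c1C)Oc1c(c(C)c(O)c3c1[C@H](OC(=O)C(C)C)OC3=O)OC2=O | intermediate
20 | (1R)-1,4-dihydroxy-10-methoxy-5,8,11-trimethyl-1H-isobenzofuro[4,5-b][1,4]benzodioxepine-3,7-dione | COc1cc(C)c2c(c1C)Oc1c(c(C)c(O)c3c1[C@H](O)OC3=O)OC2=O | target

## Step count and least certain steps

Total step count: 13. Longest linear sequence: 13 steps, from 1 to 20; compounds 5, 7 and 11 are purchased.

**Step 7 (key step).** The conjugate addition may be slow and reversible, because the α-aryloxy oxygen feeds electron density into the alkene and the acetal crowds Cf. That leaves time for methoxide to cleave the β-keto ester by retro-Claisen deacylation. The fallback reverses the order of the two bond formations and sets out from 10 and 11. The dianion of 11 (NaH, then n-BuLi, THF, 0 °C) is acylated at its ethyl-ketone carbon by the ester of 10 at −78 °C, forming Cb–Cc first. This gives methyl 6-[2-(tert-butoxycarbonyl)-5-methoxy-3,6-dimethylphenoxy]-8,8-dimethoxy-4-methyl-3,5-dioxooct-6-enoate F1, whose enone is a much stronger acceptor than the enoate. K2CO3 in MeOH then closes Ce–Cf by intramolecular 6-endo-trig Michael addition, and the route is rejoined at 13 with the same two bonds and the same ring.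

**Step 8.** The acidity of the reduced quinone may promote loss of methanol from the acetal, followed by tautomerisation. That would aromatise ring C without oxidation and leave the benzylic carbon one oxidation level too low; further oxidation of the resorcinol is a second concern. The fallback sets out from 13. Me3SiOTf and Et3N (CH2Cl2, 0 °C) give methyl 5-[2-(tert-butoxycarbonyl)-5-methoxy-3,6-dimethylphenoxy]-6-(dimethoxymethyl)-3-methyl-2,4-bis(trimethylsilyloxy)cyclohexa-1,3-diene-1-carboxylate F2. As a 5,6-dihydroarene this should be dehydrogenated by a mild quinone (chloranil, or DDQ buffered with 2,6-lutidine) at or below room temperature, where no free acid reaches the acetal. A fluoride work-up (KF, MeOH) removes the silyl groups and returns to the route at 14.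

**Step 12.** Three processes threaten it: unselective background acylation through the ring-opened formyl carboxylate, acylation of the Cd phenol, and racemisation too slow to keep pace with acylation. The fallback sets out from 18 and uses an enzyme under base-free conditions. Burkholderia cepacia lipase with vinyl acetate in MTBE at 30 °C should acylate only the lactol hydroxyl while the substrate racemises by its own ring–chain equilibrium. The product would be (1R)-4-hydroxy-10-methoxy-5,8,11-trimethyl-3,7-dioxo-1,3-dihydro-7H-isobenzofuro[4,5-b][1,4]benzodioxepin-1-yl acetate F4, the enzyme being chosen from a panel for the (R) sense. Deacetylation under the conditions of step 13 returns to the route at 20.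

**Step 13.** The enzyme may accept the bulky acylal poorly, and during a slow reaction the freed lactol may lose enantiomeric purity by ring–chain tautomerism. The fallback sets out from 18 and uses a non-hydrolytic release. The resolution of step 12 is run with chloroacetic anhydride to give the 2-chloroacetate F5. This has the same spatial arrangement at the acetal carbon as 20, but its formal descriptor is (S) because chlorine raises the rank of the ester oxygen. Thiourea in THF at rt to 40 °C, without added base, alkylates at sulfur and cyclises onto the ester carbonyl, which releases the lactol oxygen with its C–O bonds intact and returns to the route at 20.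

**Step 5.** The anhydrous aldehyde may oligomerise or be incompletely dried, giving partial aldol addition, and on warming the ester enolate may close onto the ring A ester. The fallback sets out from 4. Rh2(OAc)4-catalysed O–H insertion of the carbenoid from methyl diazo(dimethoxyphosphoryl)acetate into the phenol gives methyl 2-[2-(tert-butoxycarbonyl)-5-methoxy-3,6-dimethylphenoxy]-2-(dimethoxyphosphoryl)acetate F3. Horner–Wadsworth–Emmons olefination with 7 (K2CO3, THF/H2O, which tolerates the commercial aqueous solution) returns to the route at 10 and bypasses 6, 8 and 9.

**Step 11.** In this doubly flanked system the formyl-assisted ester cleavage may be slower than expected, so that longer exposure to aqueous base begins to open ring B. The fallback sets out from 17 and returns at 18. BCl3 in CH2Cl2 (−78 to 0 °C) chelates between the Cd oxygen and the ester carbonyl and removes the ester methyl by chloride attack at carbon; aqueous work-up closes the lactol. No new compound is formed on this path (F0).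

## Further compounds

F1 | step 7 | methyl 6-[2-(tert-butoxycarbonyl)-5-methoxy-3,6-dimethylphenoxy]-8,8-dimethoxy-4-methyl-3,5-dioxooct-6-enoate | COC(=O)CC(=O)C(C)C(=O)C(Oc1c(C)c(OC)cc(C)c1C(=O)OC(C)(C)C)=CC(OC)OC
F2 | step 8 | methyl 5-[2-(tert-butoxycarbonyl)-5-methoxy-3,6-dimethylphenoxy]-6-(dimethoxymethyl)-3-methyl-2,4-bis(trimethylsilyloxy)cyclohexa-1,3-diene-1-carboxylate (stereoisomer mixture) | COC(=O)C1=C(O[Si](C)(C)C)C(C)=C(O[Si](C)(C)C)C(Oc2c(C)c(OC)cc(C)c2C(=O)OC(C)(C)C)C1C(OC)OC
F3 | step 5 | methyl 2-[2-(tert-butoxycarbonyl)-5-methoxy-3,6-dimethylphenoxy]-2-(dimethoxyphosphoryl)acetate (racemic) | COC(=O)C(Oc1c(C)c(OC)cc(C)c1C(=O)OC(C)(C)C)P(=O)(OC)OC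
F0 | step 11 | none | none
F4 | step 12 | (1R)-4-hydroxy-10-methoxy-5,8,11-trimethyl-3,7-dioxo-1,3-dihydro-7H-isobenzofuro[4,5-b][1,4]benzodioxepin-1-yl acetate | COc1cc(C)c2c(c1C)Oc1c(c(C)c(O)c3c1[C@H](OC(C)=O)OC3=O)OC2=O
F5 | step 13 | 4-hydroxy-10-methoxy-5,8,11-trimethyl-3,7-dioxo-1,3-dihydro-7H-isobenzofuro[4,5-b][1,4]benzodioxepin-1-yl 2-chloroacetate (same spatial arrangement as 20, formal descriptor 1S) | COc1cc(C)c2c(c1C)Oc1c(c(C)c(O)c3c1[C@H](OC(=O)CCl)OC3=O)OC2=O
A1 | alternative 1 | dihydrodepsidone with ring B closed, ring A a cyclohexa-1,3-diene, ring C with benzyl ester and dimethyl acetal (racemic at the ring A CH–CH3 carbon) | COC1=C(C)C2=C(C(C)C1)C(=O)Oc1c(C)c(O)c(C(=O)OCc3ccccc3)c(C(OC)OC)c1O2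
A2 | alternative 1 | benzyl 2-(dimethoxymethyl)-3,6-dihydroxy-5-methyl-4-{[4-methoxy-3,6-dimethyl-2-(trifluoromethylsulfonyloxy)cyclohexa-1,3-diene-1-carbonyl]oxy}benzoate (racemic) | COC1=C(C)C(OS(=O)(=O)C(F)(F)F)=C(C(C)C1)C(=O)Oc1c(C)c(O)c(C(=O)OCc2ccccc2)c(C(OC)OC)c1O
A3 | alternative 2 | 10-methoxy-5,8,11-trimethyl-3,7-dioxo-1,3-dihydro-7H-isobenzofuro[4,5-b][1,4]benzodioxepin-4-yl acetate (depsidone phthalide acetate) | COc1cc(C)c2c(c1C)Oc1c(c(C)c(OC(C)=O)c3c1COC3=O)OC2=O
A4 | alternative 2 | 8-acetoxy-3-methoxy-1,4,6,9-tetramethyl-11-oxo-11H-dibenzo[b,e][1,4]dioxepine-7-carboxylic acid | COc1cc(C)c2c(c1C)Oc1c(c(C)c(OC(C)=O)c(C(=O)O)c1C)OC2=O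
A5 | alternative 3 | benzyl 2-{[5,7-bis(benzyloxy)-3-methoxy-6-methyl-1-oxo-1,3-dihydroisobenzofuran-4-yl]oxy}-4-methoxy-3,6-dimethylbenzoate (racemic acetal) | COc1cc(C)c(C(=O)OCc2ccccc2)c(Oc2c(OCc3ccccc3)c(C)c(OCc3ccccc3)c3C(=O)OC(OC)c23)c1C
A6 | alternative 3 | 4-methoxy-3,6-dimethyl-2H-pyran-2-one | COc1cc(C)oc(=O)c1C
A7 | alternative 3 | benzyl 3-{[5,7-bis(benzyloxy)-3-methoxy-6-methyl-1-oxo-1,3-dihydroisobenzofuran-4-yl]oxy}prop-2-ynoate (racemic acetal) | O=C(OCc1ccccc1)C#COc1c(OCc2ccccc2)c(C)c(OCc2ccccc2)c2C(=O)OC(OC)c12
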